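The flavonol C ring carries an enolone, C3–OH beside C4=O, which is the enol of a chroman-3,4-dione and lies one oxidation level above an acyloin; C3 and C4 can therefore both enter as aldehyde carbons. The whole plan rests on joining them: an N-heterocyclic carbene turns the aliphatic aldehyde into an acyl-anion equivalent that adds to the aryl aldehyde, forming C3–C4 and closing the pyranone ring in one redox-neutral operation. The precursor is a fully substituted benzaldehyde (2-OBn, 3,4,5-OMe) whose 6-oxygen bears a CH(4-benzyloxyphenyl)CHO arm. Iodine oxidation and hydrogenolysis then give the achiral target.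

Key step: step 11

Assumption: the target has no stereogenic element, so the enantiomer requirement is met trivially; chiral intermediates are carried as racemates or diastereomer mixtures, and their centres become sp2 in step 12.
Remark on regiochemistry: because the carbene engages the aliphatic aldehyde, the first ring-closed ketol carries its ketone at C3 (18); the aryl-conjugated 3-hydroxychroman-4-one 19 arises from it by ketol transposition in the same flask.
Remark on precursor design: the aryl formyl group is placed on the free phenol before etherification, so the acid-labile 4-alkoxybenzylic aryl ether never meets a formylating Lewis acid; both aldehydes are then unveiled together from a diol.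

Step 1
Reactants: 1 2,3,4-trimethoxybenzaldehyde
Product: 2 5-bromo-2,3,4-trimethoxybenzaldehyde
Conditions: NBS (1.1 equiv), MeCN, rt to 50 °C
Reagents that add atoms: N-bromosuccinimide, O=C1CCC(=O)N1Br
Why: Electrophilic aromatic bromination should go to C5, the only position that is ortho/para to two methoxy groups and meta to the deactivating formyl group.

Step 2
Reactants: 2 5-bromo-2,3,4-trimethoxybenzaldehyde
Product: 4 5-bromo-2,3,4-trimethoxyphenol, via aryl formate 3 (not isolated)
Conditions: mCPBA (1.3 equiv), CH2Cl2, rt; NaHCO3 wash; then K2CO3 (cat.), MeOH, rt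
Reagents that add atoms: meta-chloroperoxybenzoic acid, OOC(=O)c1cccc(Cl)c1
Why: Baeyer–Villiger (Dakin-type) oxidation of an electron-rich benzaldehyde proceeds with aryl migration to formate 3, and carbonate-catalysed methanolysis then frees the phenol exactly where the formyl group stood.

Step 3
Reactants: 4 5-bromo-2,3,4-trimethoxyphenol; 5 benzyl bromide
Product: 6 1-(benzyloxy)-5-bromo-2,3,4-trimethoxybenzene
Conditions: BnBr (1.1 equiv), K2CO3, DMF, rt
Reagents that add atoms: benzyl bromide (5), BrCc1ccccc1
Why: Williamson etherification of the phenoxide with a reactive benzylic halide, with no other nucleophilic site present.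

Step 4
Reactants: 6 1-(benzyloxy)-5-bromo-2,3,4-trimethoxybenzene
Product: 9 5-(benzyloxy)-2,3,4-trimethoxyphenol, via aryllithium 7 (not isolated), via dimethyl arylboronate 8 (not isolated)
Conditions: n-BuLi (1.05 equiv), THF, −78 °C; B(OMe)3, −78 °C to rt; then 30% aq. H2O2, 0 °C to rt
Reagents that add atoms: hydrogen peroxide, OO (oxygen of the new phenol); n-butyllithium, [Li]CCCC, and trimethyl borate, COB(OC)OC, leave atoms only in intermediates 7 and 8
Why: Bromine–lithium exchange at −78 °C is much faster than deprotonation of the benzyl ether, and borylation followed by the peroxide-induced 1,2-aryl shift from boron to oxygen (boronate oxidation) places the hydroxyl on the former C–Br carbon.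

Step 5
Reactants: 9 5-(benzyloxy)-2,3,4-trimethoxyphenol
Product: 11 6-(benzyloxy)-2-hydroxy-3,4,5-trimethoxybenzaldehyde, via hydroxymethylphenol 10 (not isolated)
Conditions: MgCl2 (2 equiv), Et3N (4 equiv), (CH2O)n (6 equiv), MeCN, reflux
Reagents that add atoms: formaldehyde (as paraformaldehyde), C=O
Why: In the magnesium-mediated ortho-formylation (Casnati–Skattebøl) the magnesium phenoxide delivers formaldehyde to the only free ring carbon, which is ortho to the hydroxyl, and a second formaldehyde oxidises hydroxymethyl intermediate 10 by hydride transfer.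

Step 6
Reactants: 12 4-hydroxymandelic acid (racemic); 5 benzyl bromide
Product: 13 benzyl 2-[4-(benzyloxy)phenyl]-2-hydroxyacetate (racemic)
Conditions: BnBr (2.2 equiv), K2CO3 (2.5 equiv), DMF, rt
Reagents that add atoms: benzyl bromide (5), BrCc1ccccc1
Why: Carbonate deprotonates only the carboxylic acid and the phenol, so double Williamson-type O-benzylation should give the ester ether and leave the secondary alcohol free, the stereocentre staying racemic.

Step 7
Reactants: 13 benzyl 2-[4-(benzyloxy)phenyl]-2-hydroxyacetate (racemic)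
Product: 14 benzyl 2-bromo-2-[4-(benzyloxy)phenyl]acetate (racemic)
Conditions: CBr4 (1.3 equiv), PPh3 (1.3 equiv), CH2Cl2, 0 °C
Reagents that add atoms: carbon tetrabromide, BrC(Br)(Br)Br
Why: Appel bromination converts the activated secondary alcohol into the bromide under neutral conditions; the C–Br centre is racemic and its configuration is irrelevant.

Step 8
Reactants: 11 6-(benzyloxy)-2-hydroxy-3,4,5-trimethoxybenzaldehyde; 14 benzyl 2-bromo-2-[4-(benzyloxy)phenyl]acetate (racemic)
Product: 15 benzyl 2-[3-(benzyloxy)-2-formyl-4,5,6-trimethoxyphenoxy]-2-[4-(benzyloxy)phenyl]acetate (racemic)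
Conditions: K2CO3 (1.5 equiv), DMF, rt
Reagents that add atoms: none
Why: Williamson SN2 displacement at an α-bromo ester, an electrophile activated by the adjacent carbonyl, should tolerate the hindered phenoxide, and the new ether stereocentre (future C2) forms as a racemate that is destroyed later.

Step 9
Reactants: 15 benzyl 2-[3-(benzyloxy)-2-formyl-4,5,6-trimethoxyphenoxy]-2-[4-(benzyloxy)phenyl]acetate (racemic)
Product: 16 2-[3-(benzyloxy)-2-(hydroxymethyl)-4,5,6-trimethoxyphenoxy]-2-[4-(benzyloxy)phenyl]ethan-1-ol (racemic)
Conditions: LiAlH4 (1.5 equiv), THF, 0 °C; Fieser work-up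
Reagents that add atoms: none
Why: Lithium aluminium hydride reduces the aldehyde and the ester to primary alcohols in one operation while aryl and benzyl ethers are inert.

Step 10
Reactants: 16 2-[3-(benzyloxy)-2-(hydroxymethyl)-4,5,6-trimethoxyphenoxy]-2-[4-(benzyloxy)phenyl]ethan-1-ol (racemic)
Product: 17 2-(benzyloxy)-6-{1-[4-(benzyloxy)phenyl]-2-oxoethoxy}-3,4,5-trimethoxybenzaldehyde (racemic)
Conditions: Dess–Martin periodinane (3 equiv), CH2Cl2, 0 °C to rt; Na2S2O3/NaHCO3 work-up; used at once
Reagents that add atoms: none
Why: Dess–Martin oxidation converts both primary alcohols to aldehydes under neutral, non-basic conditions, which avoids enolisation of the α-aryl-α-aryloxy aldehyde.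

Step 11
Reactants: 17 2-(benzyloxy)-6-{1-[4-(benzyloxy)phenyl]-2-oxoethoxy}-3,4,5-trimethoxybenzaldehyde (racemic)
Product: 19 5-(benzyloxy)-2-[4-(benzyloxy)phenyl]-3-hydroxy-6,7,8-trimethoxychroman-4-one (racemic diastereomer mixture), via 4-hydroxychroman-3-one ketol 18 (not isolated)
Conditions: 6,7-dihydro-2-(pentafluorophenyl)-5H-pyrrolo[2,1-c][1,2,4]triazol-2-ium tetrafluoroborate (15 mol%), i-Pr2NEt (1 equiv), degassed toluene (0.02 M), Ar, rt then 40 °C
Reagents that add atoms: none
Why: The triazolylidene adds reversibly to both aldehydes, but only the aliphatic one (C3) is expected to reach a Breslow intermediate, because the aryl aldehyde is flanked by two ortho-alkoxy groups; the C3 acyl-anion equivalent then attacks the aryl aldehyde carbon C4 and the carbene is expelled, giving ketol 18 with the ketone at C3. The closest known reaction type is the carbene-catalysed intramolecular crossed benzoin that turns salicylaldehyde-derived keto-aldehydes into 3-hydroxychroman-4-ones, together with chemoselective crossed benzoins in which an ortho-substituted benzaldehyde is the acceptor. The pyranone ring closes in a 6-exo-trig mode (C3 onto the C4 carbonyl; ring O1–C2–C3–C4–C4a–C8a). The amine base should then transpose the ketol through the C3/C4 enediol, as benzylic acyloins of the phenylacetylcarbinol type do, to the aryl-conjugated ketone 19, the thermodynamic isomer. The carbinol centre (C4 in 18, C3 in 19) is set without control and under equilibration should favour the 2,3-trans arrangement, which is irrelevant because C2 and C3 both become sp2 in step 12. The step needs ring closure to win over dimerisation, over enolisation at C2 and over loss of the aryloxide from the Breslow intermediate; high dilution, a weak amine base, a non-polar solvent and the six-membered transition state are meant to secure this.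

Step 12
Reactants: 19 5-(benzyloxy)-2-[4-(benzyloxy)phenyl]-3-hydroxy-6,7,8-trimethoxychroman-4-one (racemic diastereomer mixture)
Product: 21 5-(benzyloxy)-2-[4-(benzyloxy)phenyl]-3-hydroxy-6,7,8-trimethoxy-4H-chromen-4-one, via chroman-3,4-dione 20 (not isolated)
Conditions: I2 (1.1 equiv), KOAc (3 equiv), AcOH, 90 °C
Reagents that add atoms: none
Why: Iodine/acetate dehydrogenation of an acyloin (the classical dihydroflavonol-to-flavonol oxidation) proceeds by α-iodination of the enol and loss of HI to dione 20, which enolises to the aromatic pyranone, so every diastereomer and any residual regioisomeric ketol converge and both stereocentres vanish.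

Step 13
Reactants: 21 5-(benzyloxy)-2-[4-(benzyloxy)phenyl]-3-hydroxy-6,7,8-trimethoxy-4H-chromen-4-one
Product: 22 3,5-dihydroxy-2-(4-hydroxyphenyl)-6,7,8-trimethoxy-4H-chromen-4-one (3,5,4'-trihydroxy-6,7,8-trimethoxyflavone)
Conditions: H2 (1 atm), 10% Pd/C, THF–MeOH, rt
Reagents that add atoms: none
Why: Catalytic hydrogenolysis cleaves both benzyl aryl ethers while the methyl ethers and the flavonol core are unaffected; the product has no stereocentre.

Compound list
1 | 2,3,4-trimethoxybenzaldehyde | COc1ccc(C=O)c(OC)c1OC | starting material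
2 | 5-bromo-2,3,4-trimethoxybenzaldehyde | O=Cc1cc(Br)c(OC)c(OC)c1OC | intermediate
3 | 5-bromo-2,3,4-trimethoxyphenyl formate | O=COc1cc(Br)c(OC)c(OC)c1OC | intermediate (not isolated)
4 | 5-bromo-2,3,4-trimethoxyphenol | Oc1cc(Br)c(OC)c(OC)c1OC | intermediate
5 | benzyl bromide | BrCc1ccccc1 | starting material
6 | 1-(benzyloxy)-5-bromo-2,3,4-trimethoxybenzene | Brc1cc(OCc2ccccc2)c(OC)c(OC)c1OC | intermediate
7 | [5-(benzyloxy)-2,3,4-trimethoxyphenyl]lithium | [Li]c1cc(OCc2ccccc2)c(OC)c(OC)c1OC | intermediate (not isolated)
8 | dimethyl [5-(benzyloxy)-2,3,4-trimethoxyphenyl]boronate | COB(OC)c1cc(OCc2ccccc2)c(OC)c(OC)c1OC | intermediate (not isolated)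
9 | 5-(benzyloxy)-2,3,4-trimethoxyphenol | Oc1cc(OCc2ccccc2)c(OC)c(OC)c1OC | intermediate
10 | 3-(benzyloxy)-2-(hydroxymethyl)-4,5,6-trimethoxyphenol | OCc1c(O)c(OC)c(OC)c(OC)c1OCc1ccccc1 | intermediate (not isolated)
11 | 6-(benzyloxy)-2-hydroxy-3,4,5-trimethoxybenzaldehyde | O=Cc1c(O)c(OC)c(OC)c(OC)c1OCc1ccccc1 | intermediate
12 | 4-hydroxymandelic acid (racemic) | OC(=O)C(O)c1ccc(O)cc1 | starting material
13 | benzyl 2-[4-(benzyloxy)phenyl]-2-hydroxyacetate (racemic) | O=C(OCc1ccccc1)C(O)c1ccc(OCc2ccccc2)cc1 | intermediate
14 | benzyl 2-bromo-2-[4-(benzyloxy)phenyl]acetate (racemic) | O=C(OCc1ccccc1)C(Br)c1ccc(OCc2ccccc2)cc1 | intermediate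
15 | benzyl 2-[3-(benzyloxy)-2-formyl-4,5,6-trimethoxyphenoxy]-2-[4-(benzyloxy)phenyl]acetate (racemic) | O=Cc1c(OCc2ccccc2)c(OC)c(OC)c(OC)c1OC(C(=O)OCc1ccccc1)c1ccc(OCc2ccccc2)cc1 | intermediate
16 | 2-[3-(benzyloxy)-2-(hydroxymethyl)-4,5,6-trimethoxyphenoxy]-2-[4-(benzyloxy)phenyl]ethan-1-ol (racemic) | OCc1c(OCc2ccccc2)c(OC)c(OC)c(OC)c1OC(CO)c1ccc(OCc2ccccc2)cc1 | intermediate
17 | 2-(benzyloxy)-6-{1-[4-(benzyloxy)phenyl]-2-oxoethoxy}-3,4,5-trimethoxybenzaldehyde (racemic) | O=Cc1c(OCc2ccccc2)c(OC)c(OC)c(OC)c1OC(C=O)c1ccc(OCc2ccccc2)cc1 | intermediate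
18 | 5-(benzyloxy)-2-[4-(benzyloxy)phenyl]-4-hydroxy-6,7,8-trimethoxychroman-3-one (racemic diastereomer mixture) | O=C1C(O)c2c(OCc3ccccc3)c(OC)c(OC)c(OC)c2OC1c1ccc(OCc2ccccc2)cc1 | intermediate (not isolated)
19 | 5-(benzyloxy)-2-[4-(benzyloxy)phenyl]-3-hydroxy-6,7,8-trimethoxychroman-4-one (racemic diastereomer mixture) | O=C1c2c(OCc3ccccc3)c(OC)c(OC)c(OC)c2OC(c2ccc(OCc3ccccc3)cc2)C1O | intermediate
20 | 5-(benzyloxy)-2-[4-(benzyloxy)phenyl]-6,7,8-trimethoxychroman-3,4-dione (racemic) | O=C1C(=O)c2c(OCc3ccccc3)c(OC)c(OC)c(OC)c2OC1c1ccc(OCc2ccccc2)cc1 | intermediate (not isolated)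
21 | 5-(benzyloxy)-2-[4-(benzyloxy)phenyl]-3-hydroxy-6,7,8-trimethoxy-4H-chromen-4-one | COc1c(OC)c(OCc2ccccc2)c2c(=O)c(O)c(-c3ccc(OCc4ccccc4)cc3)oc2c1OC | intermediate
22 | 3,5-dihydroxy-2-(4-hydroxyphenyl)-6,7,8-trimethoxy-4H-chromen-4-one | COc1c(OC)c(O)c2c(=O)c(O)c(-c3ccc(O)cc3)oc2c1OC | target

Total step count: 13. Longest linear sequence: 11 steps (steps 1–5 and 8–13, from 2,3,4-trimethoxybenzaldehyde); the mandelate branch (steps 6–7) joins at step 8.

Steps most likely to fail

Step 11. The Breslow intermediate may expel the neighbouring aryloxide (internal redox to an aryl ester) instead of closing the ring. The base may also enolise C2 and trigger a five-membered aldol closure onto the aryl aldehyde, or intermolecular benzoin coupling may compete; incomplete ketol transposition would be harmless, since step 12 converges. Fallback: setting out from dialdehyde 17, samarium(II) iodide in THF at −78 °C should reduce the aromatic aldehyde preferentially to its ketyl, which adds to the adjacent aliphatic aldehyde in a six-membered pinacol cyclisation. This would give 5-(benzyloxy)-2-[4-(benzyloxy)phenyl]-6,7,8-trimethoxychroman-3,4-diol F1. Swern oxidation of both carbinols (DMSO, oxalyl chloride, Et3N, −78 °C to rt) should then give dione 20, which enolises to flavonol 21, where the route resumes at step 13.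

Step 10. The first-formed aldehyde may be trapped as a lactol by the remaining hydroxyl and over-oxidised to a lactone, and the labile α-aryl-α-aryloxy aldehyde may be lost on work-up. Fallback: setting out from ester aldehyde 15, the aryl aldehyde is masked with trimethyl orthoformate, MeOH and catalytic PPTS as benzyl 2-[3-(benzyloxy)-2-(dimethoxymethyl)-4,5,6-trimethoxyphenoxy]-2-[4-(benzyloxy)phenyl]acetate F2. Partial reduction of the α-aryloxy ester with DIBAL-H in toluene at −78 °C should give 2-[3-(benzyloxy)-2-(dimethoxymethyl)-4,5,6-trimethoxyphenoxy]-2-[4-(benzyloxy)phenyl]acetaldehyde F3. Brief hydrolysis of the very electron-rich aryl acetal with aqueous oxalic acid in THF at 0 °C returns to the route at dialdehyde 17, with no diol and no double oxidation.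

Step 8. Substitution at the hindered, hydrogen-bonded phenoxide may be slow, and the ester enolate of the product may close onto the neighbouring formyl group in a five-membered aldol. Fallback: setting out from aldehyde 11, NaBH4 in MeOH at 0 °C gives hydroxymethylphenol 10, whose phenoxide (K2CO3, acetone) is alkylated with bromo ester 14 in the absence of any carbonyl electrophile on the ring. This would give benzyl 2-[3-(benzyloxy)-2-(hydroxymethyl)-4,5,6-trimethoxyphenoxy]-2-[4-(benzyloxy)phenyl]acetate F4. LiAlH4 reduction of F4, or of any lactone formed from it, returns to the route at diol 16.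

Further compounds
F1 | step 11 | 5-(benzyloxy)-2-[4-(benzyloxy)phenyl]-6,7,8-trimethoxychroman-3,4-diol (racemic diastereomer mixture) | OC1c2c(OCc3ccccc3)c(OC)c(OC)c(OC)c2OC(c2ccc(OCc3ccccc3)cc2)C1O
F2 | step 10 | benzyl 2-[3-(benzyloxy)-2-(dimethoxymethyl)-4,5,6-trimethoxyphenoxy]-2-[4-(benzyloxy)phenyl]acetate (racemic) | COC(OC)c1c(OCc2ccccc2)c(OC)c(OC)c(OC)c1OC(C(=O)OCc1ccccc1)c1ccc(OCc2ccccc2)cc1
F3 | step 10 | 2-[3-(benzyloxy)-2-(dimethoxymethyl)-4,5,6-trimethoxyphenoxy]-2-[4-(benzyloxy)phenyl]acetaldehyde (racemic) | COC(OC)c1c(OCc2ccccc2)c(OC)c(OC)c(OC)c1OC(C=O)c1ccc(OCc2ccccc2)cc1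
F4 | step 8 | benzyl 2-[3-(benzyloxy)-2-(hydroxymethyl)-4,5,6-trimethoxyphenoxy]-2-[4-(benzyloxy)phenyl]acetate (racemic) | OCc1c(OCc2ccccc2)c(OC)c(OC)c(OC)c1OC(C(=O)OCc1ccccc1)c1ccc(OCc2ccccc2)cc1
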